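Readings and results were generated by integration with made-up constants.

Slowness showed in the substrate readings: in the green run they were still falling from 29.2% to 6.4% between 1.33 min and 3.00 min, while the isomer of the product read level within the scatter. So I treated the fate of the other conformer as a fast affair, over by the second reading, and kept a ledger of it.

common to all: catalyst 2.5 mol%

|  | substrate | other conformer | remark | time |
|---|---|---|---|---|
| green | 0.70 M | 0.25 equiv | run made earlier |  |
| teal | 1.1 M | 0.25 equiv | run made earlier |  |
| flask | 0.50 M | 0.250 equiv |  | 3.0 min |

| run | time / min | isomer of the product / % | target / % | substrate / % |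
|---|---|---|---|---|
| green | 0.667 | 4.4 | 20.0 | 54.8 |
| green | 1.33 | 6.9 | 23.4 | 29.2 |
| green | 2.00 | 6.3 | 24.8 | 14.7 |
| green | 3.00 | 7.7 | 20.7 | 6.4 |
| green | 4.00 | 6.4 | 14.4 | 4.1 |
| teal | 0.667 | 8.3 | 24.9 | 37.2 |
| teal | 1.33 | 8.9 | 23.6 | 12.8 |
| teal | 2.00 | 8.0 | 19.2 | 4.0 |
| teal | 3.00 | 11.3 | 14.3 | 0 |
| teal | 4.00 | 6.8 | 7.7 | 0 |

(readings scatter by 1 percentage point)

- the earlier runs were read with a standard deviation of 1 percentage point

* share of isomer of the product in isomer of the product plus target at 1.2 s
* share of isomer of the product in isomer of the product plus target at 3.0 min
* which of isomer of the product and target there is more of at 3.0 min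

I treated the other conformer as the limiting reagent of the isomer's route; it is 20.0% of what is charged in each flask. I booked it under two entries: isomer of the product, and a remainder that I assumed returned to substrate. If catalyst captures it in a pseudo-first-order step, while the return does not involve catalyst, the odds between the entries grow in proportion to the catalyst concentration C.

From the second reading on, the isomer averaged 6.83% in the green run and 8.75% in the teal run. Dividing the odds by C gave 29.6 M⁻¹ and 28.3 M⁻¹. I averaged these readings into the capture constant κ, the isomer entry over the remainder entry per molar catalyst: 28.9 M⁻¹.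

For the flask, C is 0.0125 M, so the odds are 0.362. The isomer entry is 5.31% and the remainder 14.7%, which closes the books. Taking target at its read peak of about 24.8%, I reckoned an isomer share of 17.6% at 3.0 min, with target ahead of the isomer. The readings begin at 0.667 min, so I had no figure of my own for 1.2 s.

The forecast gave an isomer share of 17% at 1.2 s and 24% at 3.0 min, with target ahead, a later share above mine, on the ground that “The share rises later because target is lost faster than isomer.”

The flask gave 37.5% at 1.2 s and 20.9% at 3.0 min, with target ahead.

    substrate ⇌ other conformer (K = 0.0275, k = 0.00362 s⁻¹)
    substrate + catalyst → catalyst + target (k = 0.622 M⁻¹ s⁻¹)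
    catalyst + other conformer → catalyst + isomer of the product (k = 1.62 M⁻¹ s⁻¹)
    substrate + target → side product (k = 0.0250 M⁻¹ s⁻¹)
    catalyst + target → catalyst + over-reaction product (k = 0.306 M⁻¹ s⁻¹)

At 0.300 min the flask held 3.15% of other conformer. At 3.00 min its isomer stood at 6.31%, which is 1 point above the entry from κ. In the neighbour flask with 6.2 mol% of catalyst, κ gives odds of 0.897 and an isomer entry of 9.46%. The computed amount there is 9.41%.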